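(The numbers in the tables come from a simulation on assumed constants, noise included.)

The time of reading in this flask is no clock time but the moment when 5.0 % of the E has left, and at that moment the lag seen in both earlier runs should still be running. The rate of making G then depends on how much intermediate has piled up and on how much Q and J work on it.

| flask | E | J | Q | remark |
|---|---|---|---|---|
| ochre | 0.50 M | 1.5 M | 0.12 mM | run made earlier |
| violet | 0.50 M | 1.5 M | 0.50 mM | run made earlier |
| flask | 0.50 M | 1.50 M | 0.25 mM |  |

| ochre: time / h | ochre: G / % | violet: time / h | violet: G / % |
|---|---|---|---|
| 0.250 | 0.2 | 0.250 | 13.3 |
| 0.500 | 3.1 | 0.667 | 45.3 |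
| 0.833 | 7.3 | 1.33 | 70.8 |
| 1.33 | 15.3 | 2.00 | 79.3 |
| 2.00 | 23.4 | 3.00 | 82.9 |
| 4.00 | 36.2 | 4.00 | 85.8 |

(each reading ± 0.5 percentage points)

1. factor on the rate of making G when 5.0 % of the E are converted if J is charged twice over
2. factor on the rate when 5.0 % of the E are converted if Q is charged at 2.5 mM instead

- the numbers in the tables scatter by 0.5 percentage points (one standard deviation)
- what has left E counts as converted, also if it is not yet product
- no earlier run changes the charge of J; that part of a forecast is a guess

A first estimate holds the intermediate fixed and takes the rate as proportional to Q, which gives ten times the rate for the richer charge. The objection is that what has left E need not be intermediate: violet's G stands at 85.8 % after 4.00 h and climbs slowly, so part of the E seems to leave by a way that needs no Q. Taking that reading as the share of E passing through Q gives 0.0828 mM, the balance charge: the charge of Q at which the route through Q and the route without it take E equally fast, so that the share through Q is Q over Q plus the balance charge.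

This flask then has a share of 75.1 %, and the charge of 2.5 mM has 96.8 %. The intermediate may drain before the reading, but draining and the approach to 5.0 % should both speed up with Q, so that loss should largely cancel in the ratio. A harder doubt is that violet's slow climb may partly be dying Q, which would overstate the balance charge and pull the factor towards ten. My reckoning still commits to 12.9. For J, a guess that the route without Q goes with J doubles the balance charge, giving a share of 60.2 % and a factor of 1.60.

The forecast gives 1.6 for J, as a guess, and 9.5 for Q, on the ground that “Ten times the Q from the flask's 0.25 mM should give about ten times the rate”; my factor for Q is higher.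

The flask gives 1.57 for J and 12.9 for Q.

    E + Q → Q + D (k = 1.10 /M/s)
    J + Q + D → Q + G (k = 1.60 /M²/s)
    E + J → X (k = 6.10 × 10⁻⁵ /M/s)
    Q → L (k = 6.70 × 10⁻⁵ /s)

D is the intermediate, and X is what the route without Q makes. Taking E + J → X out of the flask lowers the apparent order in Q at the reading from 1.3 to 1.0. The same run raises this flask's rate to 1.32 times the actual one. With the balance charge of 0.0828 mM, this flask's share through Q is 75.1 % and the charge of 2.5 mM has 96.8 %, and the ratio of the two shares, 1.29, lifts the factor of ten times to 12.9.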